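(The rate constants belong to no real substance; the flask was simulated.)

The amounts first: elm and birch each took 0.050 M of Imd and differed in Ptn, 0.0550 M against 0.0660 M, over 5.0 h.

in all of them: Imd 0.050 M; time 5.0 h

|  | Ptn |
|---|---|
| elm | 0.0550 M |
| birch | 0.0660 M |

    Imd + Ptn → Byp + Imd2 (k1 = 2.93 M⁻¹ h⁻¹)
    Imd2 + Ptn ⇌ Byp + Imd3 (K2 = 10.0, k2 = 2.35 M⁻¹ h⁻¹)
    Spx ⇌ Byp, rate k3*(cs3 - [Byp]) while solid is left; crystals form when [Byp] > cs3 (cs3 = 35 mM, k3 = 5.14 h⁻¹)
    Imd + Imd2 → Sid (k4 = 0.164 M⁻¹ h⁻¹)

- which of these there is most of at the end, counted by the Imd in it, elm (Sid / Imd / Imd2 / Imd3)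
- which of these there is most of at the end, counted by the Imd in it, birch (Sid / Imd / Imd2 / Imd3)
- final amount of the leader among these, as a percentage of the Imd charged, in elm
- final amount of the leader among these, as a percentage of the Imd charged, in birch

1. I compared half-lives at the charged amounts in elm: 4.3 h for Imd by the first exchange, 5.4 h for Imd2 by the forward second exchange, and 85 h for Imd2 going to Sid. The road to Sid was much the slowest, so I set it aside.

2. Which concentration set the order? If Ptn stood still, the decay would be pseudo-first-order and leave 44.7% of the Imd in elm. But elm held 1.10 Ptn per Imd, so Ptn fell with Imd.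

3. I therefore let both partners fall. With s the surplus of Ptn over Imd, P and M their charges, k the first rate constant and t the time, the part of Imd left is s / (P·exp(s·k·t) − M). Elm gave 54.5%. This is the running-down share: the Imd left when I count the first exchange and no other step.

4. Birch, nearly the same flask, gave 47.9%. The second exchange also spends Ptn, so I expected both flasks slightly higher. In birch the exchanged part, 52.1%, is split between Imd2 and Imd3, so I committed to Imd as leader in both.

5. The forecast named Imd for elm at 55% and Imd for birch at 49%, slightly above my shares, on the ground that “the first exchange is slow at these concentrations”.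

6. The flasks gave Imd at 55.4% in elm and Imd at 49.1% in birch, so the forecast held.

Elm ended 0.90 percentage points above my share 54.5%. Birch ended lower in Imd than elm because of the difference in its charge of Ptn: the birch flask run with elm's Ptn read 55.4% Imd instead of 49.1%. On the neighbour flask with 0.022 M of Ptn, where the surplus turns negative, the same share gives 79.1%, and that flask read 79.1%.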